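The numbers in the tables were computed with made-up constants.

The reciprocal minute is the unit I reckon in, and the quantity to watch is the specific rate, ln(c(substrate) charged / c(substrate) left) divided by the elapsed time, a pseudo-first-order constant. I keep it here as the value from the last reading of Sunday's run.

| flask | substrate | reagent | free catalyst | time |
|---|---|---|---|---|
| Tuesday's | 200 mM | 500 mM | 20.0 mM |  |
| Sunday's | 200 mM | 1500 mM | 20.0 mM |  |
| Saturday's | 400 mM | 1500 mM | 20.0 mM | 9.6 min |

| run | time / min | [product] / mM |
|---|---|---|
| Tuesday's run | 0.38 | 10 |
| Tuesday's run | 0.66 | 17 |
| Tuesday's run | 1.1 | 28 |
| Tuesday's run | 1.9 | 44 |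
| Tuesday's run | 3.3 | 74 |
| Tuesday's run | 5.6 | 109 |
| Tuesday's run | 9.6 | 155 |
| Sunday's run | 0.38 | 5 |
| Sunday's run | 0.66 | 13 |
| Sunday's run | 1.1 | 15 |
| Sunday's run | 1.9 | 31 |
| Sunday's run | 3.3 | 41 |
| Sunday's run | 5.6 | 66 |
| Sunday's run | 9.6 | 108 |

(readings scatter by 3 mM)

* order of the initial rate in [reagent], near the charge of the Tuesday's run, the rate being that where two percent of its substrate are product
* product in the Saturday's run at 9.6 min, as a share of the substrate charged
* which of these the readings show (the second partner ties up the catalyst / the catalyst rests as a dimer / the substrate kills the catalyst / nothing beyond the main steps)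

- Overall: substrate + reagent -> product, with free catalyst as catalyst.
- Constant volume, constant temperature.
- A reading of a species includes what of it is bound.
- "The second partner" is reagent.
- An order is taken over about fifteen percent of the charge, up and down.

The last reading of Sunday's run gives 0.0809 /min, and that of Tuesday's run gives 0.155 /min. So tripling the reagent leaves about half of the specific rate, and the reagent charge matters strongly. Yet Saturday's run has the same 1500 mM of reagent and the same 20.0 mM of free catalyst as Sunday's run, so neither charge separates those two flasks.

The reading itself matters modestly: its scatter is 1.50% of Sunday's substrate charge. The doubled substrate charge is the number to watch. In Sunday's run the specific rate at 3.3 min is 0.0695 /min, lower than at the last reading. That gap is about twice what one reading's scatter puts on the earlier value, so I treat it as a warning. I still carry 0.0809 /min over, since it spans the very time asked, and my reckoning gives 54.0% for Saturday's run.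

The forecast says 49%, lower than my figure, with an order of −0.45 and the finding that the second partner ties up the catalyst: “The reagent therefore inhibits, which means it ties up catalyst in an off-cycle complex.”

    free catalyst + substrate → catalyst-substrate complex (12.00 /M/min)
    catalyst-substrate complex + reagent → loaded catalyst (201.6 /M/min)
    loaded catalyst → product + free catalyst (28.50 /min)
    free catalyst + reagent ⇌ idle catalyst-reagent complex, settled at all times (1.370 /M)

Saturday's run gives 53.4% of its substrate as product at 9.6 min. The order in reagent comes to −0.36, and the readings show that the second partner ties up the catalyst. As a specific rate, Saturday's share is 0.0796 /min, close to the 0.0809 /min of Sunday's run. In Tuesday's run the product came to half of the charge at 4.90 min, which puts the specific rate of that run up to then at 0.142 /min, higher than Saturday's.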